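All runs were computed on assumed constants; scatter was added.

Of the 4 questions on these flasks, the last hangs on a decision: do you charge the amber run as written, with 1400 mM of substrate on 750 mM of partner, or cut the substrate back?

| flask | substrate | partner | product | time |
|---|---|---|---|---|
| ochre | 300 mM | 750 mM |  |  |
| teal | 150 mM | 600 mM |  |  |
| green | 600 mM | 750 mM |  |  |
| red | 300 mM | 750 mM | 90.0 mM |  |
| amber | 1400 mM | 750 mM |  | 96 min |

- ochre run (time / min: [substrate] / mM): 12: 155.7; 24: 105.2; 36: 73.5; 48: 56.4; 60: 44.9; 72: 35.5; 84: 37.7; 96: 30.3
- teal run (time / min: [substrate] / mM): 12: 92.6; 24: 58.8; 36: 46.8; 48: 32.3; 60: 28.3; 72: 25.8; 84: 17.3; 96: 20.6
- green run (time / min: [substrate] / mM): 12: 347.4; 24: 258.2; 36: 215.3; 48: 187.7; 60: 169.7; 72: 157.1; 84: 145.8; 96: 139.5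
- red run (time / min: [substrate] / mM): 12: 161.9; 24: 105.1; 36: 72.5; 48: 53.7; 60: 46.6; 72: 40.1; 84: 36.1; 96: 28.8

(scatter of a reading: 2 mM)

- Overall: substrate + partner -> product.
- Constant volume, constant temperature.
- Readings of a species count what is bound in complexes too.
- An order is taken over about fifteen percent of the charge, up and down.

- order of the initial rate in [partner], near the charge of the ochre run, the rate being that where two percent of its substrate are product
- order of the initial rate in [substrate], near the charge of the ochre run, the rate being that where two percent of its substrate are product (one fixed amount of product, the same in the runs compared)
- the teal run starts with 150 mM less of substrate and of partner than the ochre run, and with no product. Compared where both hold the same amount of substrate, once fifteen percent of what the teal run was charged with has turned into product, is the teal run faster, slower or alike (within a tenth)?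
- substrate in the amber run at 96 min, as a share of the substrate charged

Start from the balance. Each turn takes one substrate and one partner, so by this count the difference between the two charges stays put, and equal charges are the zero of that scale. The ochre run stands at 450 mM of partner over, and the teal run at 450 mM. At equal substrate they should therefore hold equal partner, and the plain expectation is equal rates. Yet the teal run used 57.4 mM of substrate in its first 12 min, while the ochre run, starting that stretch from 155.7 mM, used 50.5 mM in the next 12.0 min. So I say the teal run is faster.

The amber run lies on the other side of zero: partner is the limiting reagent, with 650 mM of substrate over. Call the floor the excess of substrate charged over partner charged, as a share of the substrate charged: 46.4% in the amber run.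

For the upper end, take the green run, which was charged with the same partner as the amber run and had used 460 mM of substrate by 96 min. With twice the ochre run's substrate, the green run lost 253 mM in its first 12 min, more than the ochre run's 144 mM. So I expect the amber run to use at least the green run's amount, which leaves 67.1%.

My reckoning commits to the middle of that window, 56.8%. The window is 21 percentage points wide, and the scatter of one reading is 0.143% of the amber charge, far less than that. So I keep the charge: one reading will show where in the window the flask stands.

The forecast gives 1 for the order in partner, 0.95 for the order in substrate, faster for the teal run and 55% for the amber run, saying “For amber, partner is limiting.” Its share is lower than mine, though inside the same window.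

The flask gives 1.4 in partner, above the forecast's 1, 1.0 in substrate, faster for the teal run and 54.2% for the amber run.

    substrate + 2 partner → product + partner (0.4500 L² mol⁻² min⁻¹)
    2 partner ⇌ idle reagent dimer, settled at all times (1.200 L mol⁻¹)
    2 partner → lost reagent (0.02754 L mol⁻¹ min⁻¹)

Taking out the step from 2 partner to lost reagent moves the readings by 15 times the scatter, root mean square. The amber run's share stands 7.8 points above its floor of 46.4%. The green run has 150 mM of partner over, so the same rule gives it a floor of zero, and its substrate still read 139.5 mM, 23.3% of its charge, at 96 min.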